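Ring C is disconnected at three bonds, C4a–C4, C4–C3 and O1–C2. In the target the ketone carbon C4 is flanked by the ring-A carbon C4a and by C3, which leads to the aryl-bearing C2, and O1 hangs from C8a next to C4a, so an ortho-iodophenol, carbon monoxide and an arylacetylene map onto it exactly. One palladium-catalysed carbonylative alkynylation with in-flask amine-mediated closure builds the whole pyranone ring as a flavone. The precursor is 2-iodo-3,5-dimethoxy-6-prenylphenol, whose only free hydroxyl lies between iodine and prenyl, so a single regioisomer can form. Asymmetric conjugate reduction then sets C2, and chelation-controlled 5-O-demethylation and desilylation finish the route.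

Key step: step 7

Assumption (stereochemistry): the target is the (2S)-flavanone (O1 > C1' > C3 > H). The ligand antipode written in step 8 is taken to deliver hydride to the Re face of C2; if a first run shows the opposite sense, the mirror-image ligand is used and nothing else changes.

Remark (design): iodine is introduced before the side-chain alkene exists, and the prenyl group is built by allyl ether rearrangement and cross-metathesis. The 4'-oxygen carries a triisopropylsilyl group, which withstands carbonate in methanol and hot secondary amine.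

Step 1
Reactants: 1 3,5-dimethoxyphenol
Product: 2 2-iodo-3,5-dimethoxyphenol
Conditions: NIS (1.0 equiv), CH2Cl2, −20 → 0 °C
Reagents that add atoms: N-iodosuccinimide, O=C1CCC(=O)N1I
Why: Electrophilic aromatic iodination of this phloroglucinol-type phenol needs no acid, and in a non-polar solvent hydrogen-bond-assisted delivery of iodine plus the two equivalent ortho sites should favour C2 over the C4 position squeezed between two methoxyls (a minor 4-iodo isomer is removable by chromatography); iodine goes in before any alkene exists, so iodoetherification cannot compete.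

Step 2
Reactants: 2 2-iodo-3,5-dimethoxyphenol; 3 allyl bromide
Product: 4 1-(allyloxy)-2-iodo-3,5-dimethoxybenzene
Conditions: K2CO3, acetone, 56 °C
Reagents that add atoms: none
Why: Williamson O-allylation (SN2 of the phenoxide on a primary allylic bromide) with a weak base in acetone is selective for oxygen and leaves the aryl iodide untouched.

Step 3
Reactants: 4 1-(allyloxy)-2-iodo-3,5-dimethoxybenzene
Product: 5 2-allyl-6-iodo-3,5-dimethoxyphenol
Conditions: PhNEt2, 170 °C
Reagents that add atoms: none
Why: Aromatic Claisen rearrangement ([3,3]-sigmatropic shift, then tautomerisation) can deliver the allyl group only to C6, the one ortho carbon that bears hydrogen, the electron-rich ring lets it run below the temperature at which the C–I bond suffers, and the basic solvent suppresses acid-catalysed cyclisation of the ortho-allylphenol.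

Step 4
Reactants: 5 2-allyl-6-iodo-3,5-dimethoxyphenol; 6 2-methyl-2-butene
Product: 7 2-iodo-3,5-dimethoxy-6-(3-methylbut-2-en-1-yl)phenol (2-iodo-3,5-dimethoxy-6-prenylphenol)
Conditions: (H2IMes)(PCy3)Cl2Ru=CHPh (5 mol%), 2-methyl-2-butene (excess), CH2Cl2, 40 °C
Reagents that add atoms: none
Why: Olefin cross-metathesis of a terminal allyl arene with excess 2-methyl-2-butene is the standard allyl-to-prenyl conversion, tolerates the free phenol and the aryl iodide, and is driven by loss of propene.

Step 5
Reactants: 8 4-iodophenol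
Product: 9 (4-iodophenoxy)triisopropylsilane
Conditions: TIPSCl, imidazole, DMF, rt
Reagents that add atoms: triisopropylsilyl chloride, CC(C)[Si](Cl)(C(C)C)C(C)C
Why: Imidazole-assisted O-silylation of a phenol; the bulky silyl ether is chosen because it must survive carbonate in methanol, hot diethylamine, copper hydride and magnesium iodide, yet leave under mildly acidic fluoride.

Step 6
Reactants: 9 (4-iodophenoxy)triisopropylsilane; 10 trimethylsilylacetylene
Product: 12 (4-ethynylphenoxy)triisopropylsilane, via TMS-alkyne 11 (not isolated)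
Conditions: PdCl2(PPh3)2 (2 mol%), CuI (4 mol%), Et3N, THF, rt; then MeOH, K2CO3 (0.2 equiv), rt
Reagents that add atoms: none
Why: Sonogashira coupling of the aryl iodide with the terminal alkyne, followed by carbonate-catalysed methanolysis of the alkynyl C–Si bond, which is far faster than attack on the hindered aryl O–Si(iPr)3 bond.

Step 7
Reactants: 7 2-iodo-3,5-dimethoxy-6-prenylphenol; 12 (4-ethynylphenoxy)triisopropylsilane; 13 carbon monoxide
Product: 16 5,7-dimethoxy-8-(3-methylbut-2-en-1-yl)-2-[4-(triisopropylsilyloxy)phenyl]-4H-chromen-4-one, via ynone 14 (not isolated), via enaminone 15 (not isolated)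
Conditions: PdCl2(dppf) (5 mol%), CO (20 bar), Et2NH, 120 °C
Reagents that add atoms: none
Why: Pd(0) inserts into the C–I bond of 7, CO migratory insertion gives an aroylpalladium species, and amine-assisted alkynylation with 12 followed by reductive elimination forges C4a–C4 and C4–C3 in ynone 14. Diethylamine then adds to the ynone to give β-aminoenone 15, and the ortho-hydroxyl displaces the amine at the β-carbon to form O1–C2. The closest known reaction is the carbonylative Sonogashira coupling and annulation of 2-iodophenols with terminal alkynes in a secondary amine, which gives flavones. The pyranone ring closes in a 6-endo sense (formally 6-endo-dig on the ynone, realised as addition–elimination on the enaminone), and no stereocentre is formed. Carbonylative coupling must beat direct alkynylation, which is secured by CO pressure, the absence of copper and a di-ortho-substituted arylpalladium that inserts CO readily; flavone must beat aurone, which the amine pathway through 15 secures. Regiochemistry needs no control because 7 has a single free hydroxyl, flanked by the iodine and the prenyl group.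

Step 8
Reactants: 16 5,7-dimethoxy-8-prenyl-4'-(triisopropylsilyloxy)flavone
Product: 18 (2S)-5,7-dimethoxy-8-prenyl-4'-(triisopropylsilyloxy)flavanone, via silyl enol ether 17 (not isolated)
Conditions: Cu(OAc)2 (5 mol%), (S)-DTBM-SEGPHOS (5.5 mol%), (EtO)2MeSiH (3 equiv), toluene, 0 → 25 °C; then AcOH, THF–H2O, 0 °C
Reagents that add atoms: none
Why: Copper hydride-catalysed asymmetric conjugate reduction of a 2-substituted chromone: the bisphosphine-ligated Cu–H transfers hydride to the Re face of C2 (ligand control), which sets 2S, the copper enolate is trapped by the silane as silyl enol ether 17 so that neither ring opening nor 1,2-reduction follows, and mild acid hydrolysis releases the ketone while the prenyl alkene and the aryl silyl ether stay inert.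

Step 9
Reactants: 18 (2S)-5,7-dimethoxy-8-prenyl-4'-(triisopropylsilyloxy)flavanone
Product: 19 (2S)-5-hydroxy-7-methoxy-8-prenyl-4'-(triisopropylsilyloxy)flavanone
Conditions: MgI2·OEt2 (3 equiv), THF, 50 °C; then 0.5 M HCl, aq. Na2S2O3
Reagents that add atoms: none
Why: Chelation-controlled ether cleavage: magnesium bridges the C4 carbonyl oxygen and O5, so iodide removes only the peri methyl group by SN2, the 7-methoxyl, silyl ether and prenyl group are not activated, and the non-basic medium should not enolise C3, so C2 keeps its configuration.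

Step 10
Reactants: 19 (2S)-5-hydroxy-7-methoxy-8-prenyl-4'-(triisopropylsilyloxy)flavanone
Product: 20 Mundulea flavanone B, (2S)-5-hydroxy-2-(4-hydroxyphenyl)-7-methoxy-8-(3-methylbut-2-en-1-yl)chroman-4-one
Conditions: HF·pyridine, pyridine, THF, 0 °C → rt
Reagents that add atoms: none
Why: Fluoride cleavage of the aryl silyl ether under buffered, slightly acidic conditions, which avoids the 4'-phenoxide that would open ring C through a quinone methide and so racemise C2 or reclose onto O5 (Wessely–Moser-type shift of the prenyl group to C6).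

Compound list
1 | 3,5-dimethoxyphenol | COc1cc(O)cc(OC)c1 | starting material
2 | 2-iodo-3,5-dimethoxyphenol | COc1cc(OC)c(I)c(O)c1 | intermediate
3 | allyl bromide | C=CCBr | starting material
4 | 1-(allyloxy)-2-iodo-3,5-dimethoxybenzene | COc1cc(OC)c(I)c(OCC=C)c1 | intermediate
5 | 2-allyl-6-iodo-3,5-dimethoxyphenol | COc1cc(OC)c(CC=C)c(O)c1I | intermediate
6 | 2-methyl-2-butene | CC=C(C)C | starting material
7 | 2-iodo-3,5-dimethoxy-6-(3-methylbut-2-en-1-yl)phenol | COc1cc(OC)c(CC=C(C)C)c(O)c1I | intermediate
8 | 4-iodophenol | Oc1ccc(I)cc1 | starting material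
9 | (4-iodophenoxy)triisopropylsilane | CC(C)[Si](Oc1ccc(I)cc1)(C(C)C)C(C)C | intermediate
10 | trimethylsilylacetylene | C#C[Si](C)(C)C | starting material
11 | triisopropyl{4-[(trimethylsilyl)ethynyl]phenoxy}silane | CC(C)[Si](Oc1ccc(C#C[Si](C)(C)C)cc1)(C(C)C)C(C)C | intermediate (not isolated)
12 | (4-ethynylphenoxy)triisopropylsilane | C#Cc1ccc(O[Si](C(C)C)(C(C)C)C(C)C)cc1 | intermediate
13 | carbon monoxide | [C-]#[O+] | starting material
14 | 1-[2-hydroxy-4,6-dimethoxy-3-(3-methylbut-2-en-1-yl)phenyl]-3-[4-(triisopropylsilyloxy)phenyl]prop-2-yn-1-one | COc1cc(OC)c(C(=O)C#Cc2ccc(O[Si](C(C)C)(C(C)C)C(C)C)cc2)c(O)c1CC=C(C)C | intermediate (not isolated)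
15 | 3-(diethylamino)-1-[2-hydroxy-4,6-dimethoxy-3-(3-methylbut-2-en-1-yl)phenyl]-3-[4-(triisopropylsilyloxy)phenyl]prop-2-en-1-one (alkene geometry not defined) | CCN(CC)C(=CC(=O)c1c(OC)cc(OC)c(CC=C(C)C)c1O)c1ccc(O[Si](C(C)C)(C(C)C)C(C)C)cc1 | intermediate (not isolated)
16 | 5,7-dimethoxy-8-(3-methylbut-2-en-1-yl)-2-[4-(triisopropylsilyloxy)phenyl]-4H-chromen-4-one | COc1cc(OC)c2c(c1CC=C(C)C)oc(-c1ccc(O[Si](C(C)C)(C(C)C)C(C)C)cc1)cc2=O | intermediate
17 | (2S)-4-[diethoxy(methyl)silyloxy]-5,7-dimethoxy-8-(3-methylbut-2-en-1-yl)-2-[4-(triisopropylsilyloxy)phenyl]-2H-chromene | COc1cc(OC)c2c(c1CC=C(C)C)O[C@H](c1ccc(O[Si](C(C)C)(C(C)C)C(C)C)cc1)C=C2O[Si](C)(OCC)OCC | intermediate (not isolated)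
18 | (2S)-5,7-dimethoxy-8-(3-methylbut-2-en-1-yl)-2-[4-(triisopropylsilyloxy)phenyl]chroman-4-one | COc1cc(OC)c2c(c1CC=C(C)C)O[C@H](c1ccc(O[Si](C(C)C)(C(C)C)C(C)C)cc1)CC2=O | intermediate
19 | (2S)-5-hydroxy-7-methoxy-8-(3-methylbut-2-en-1-yl)-2-[4-(triisopropylsilyloxy)phenyl]chroman-4-one | COc1cc(O)c2c(c1CC=C(C)C)O[C@H](c1ccc(O[Si](C(C)C)(C(C)C)C(C)C)cc1)CC2=O | intermediate
20 | Mundulea flavanone B, (2S)-5-hydroxy-2-(4-hydroxyphenyl)-7-methoxy-8-(3-methylbut-2-en-1-yl)chroman-4-one | COc1cc(O)c2c(c1CC=C(C)C)O[C@H](c1ccc(O)cc1)CC2=O | target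

Total step count: 10 (steps 1–4 for the iodophenol, steps 5–6 for the alkyne, step 7 to join them, steps 8–10 to finish).
Longest linear sequence: 8 steps (steps 1–4 and 7–10, from 3,5-dimethoxyphenol).

Steps most likely to fail

1. Step 7. The aroylpalladium may be bypassed by direct alkynylation before CO insertion, which would end in a benzofuran. It may also be intercepted by diethylamine as an amide, or the ynone may close in a 5-exo sense. Fallback, from 7 and 12, rejoining the route at 14 and then 16: the same three bonds are made by polar chemistry. Iodophenol 7 is treated with n-BuLi (2.1 equiv, THF, −78 °C; O–H deprotonation, then iodine–lithium exchange) to give the C,O-dilithio species F1. Quenching with DMF gives 2-hydroxy-4,6-dimethoxy-3-(3-methylbut-2-en-1-yl)benzaldehyde F2. Alkyne 12 is deprotonated with n-BuLi to the lithium acetylide F3, which is used in excess and adds to F2 to give the racemic propargylic alcohol F4. MnO2 (CH2Cl2, rt) oxidises F4 to ynone 14, which is isolated here and closed with Et2NH in EtOH at rt, through 15, to flavone 16.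

2. Step 8. Hydride transfer to the hindered, electron-rich C2 may be slow, facial discrimination may be insufficient, or the copper enolate may eliminate the ring oxygen before it is silylated. Fallback, from 16, rejoining at 18: induction is replaced by resolution. An achiral copper hydride (Cu(OAc)2, 1,2-bis(diphenylphosphino)benzene, (EtO)2MeSiH, toluene) reduces 16 through the racemic silyl enol ether F5 to the racemic flavanone F6 after mild acid hydrolysis. Kinetic resolution by asymmetric transfer hydrogenation (Cp*RhCl(TsDPEN), HCO2H/Et3N, EtOAc, rt, stopped near half conversion, catalyst antipode chosen to consume the 2R ketone) converts the unwanted enantiomer into the cis-(2R,4R)-flavan-4-ol F7. The (2S)-flavanone 18 is left and is separated by chromatography.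

3. Step 9. Warming with a Lewis acid may erode the C2 configuration through reversible opening of ring C. Once O5 is free, reclosure onto it would also move the prenyl group to C6. Fallback, from 16, rejoining at 20: the methyl ether is cleaved while ring C is still a flat, configurationally inert flavone. MgI2·OEt2 (THF, 50 °C) converts 16 into the 5-hydroxyflavone F8. TBSOTf and 2,6-lutidine (CH2Cl2, 0 °C) give the 5-O-TBS flavone F9. The copper hydride reduction of step 8 gives, through the silyl enol ether F10, the (2S)-5-O-TBS flavanone F11. HF·pyridine (pyridine, THF) then removes both silyl groups in one operation and gives 20.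

Further compounds
F1 | step 7 | lithium 2-lithio-3,5-dimethoxy-6-(3-methylbut-2-en-1-yl)phenoxide (not isolated) | [Li]Oc1c([Li])c(OC)cc(OC)c1CC=C(C)C
F2 | step 7 | 2-hydroxy-4,6-dimethoxy-3-(3-methylbut-2-en-1-yl)benzaldehyde | COc1cc(OC)c(C=O)c(O)c1CC=C(C)C
F3 | step 7 | lithium [4-(triisopropylsilyloxy)phenyl]acetylide (not isolated) | [Li]C#Cc1ccc(O[Si](C(C)C)(C(C)C)C(C)C)cc1
F4 | step 7 | racemic 2-{1-hydroxy-3-[4-(triisopropylsilyloxy)phenyl]prop-2-yn-1-yl}-3,5-dimethoxy-6-(3-methylbut-2-en-1-yl)phenol | COc1cc(OC)c(C(O)C#Cc2ccc(O[Si](C(C)C)(C(C)C)C(C)C)cc2)c(O)c1CC=C(C)C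
F5 | step 8 | racemic 4-[diethoxy(methyl)silyloxy]-5,7-dimethoxy-8-(3-methylbut-2-en-1-yl)-2-[4-(triisopropylsilyloxy)phenyl]-2H-chromene (not isolated) | COc1cc(OC)c2c(c1CC=C(C)C)OC(c1ccc(O[Si](C(C)C)(C(C)C)C(C)C)cc1)C=C2O[Si](C)(OCC)OCC
F6 | step 8 | racemic 5,7-dimethoxy-8-(3-methylbut-2-en-1-yl)-2-[4-(triisopropylsilyloxy)phenyl]chroman-4-one | COc1cc(OC)c2c(c1CC=C(C)C)OC(c1ccc(O[Si](C(C)C)(C(C)C)C(C)C)cc1)CC2=O
F7 | step 8 | (2R,4R)-5,7-dimethoxy-8-(3-methylbut-2-en-1-yl)-2-[4-(triisopropylsilyloxy)phenyl]chroman-4-ol | COc1cc(OC)c2c(c1CC=C(C)C)O[C@@H](c1ccc(O[Si](C(C)C)(C(C)C)C(C)C)cc1)C[C@H]2O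
F8 | step 9 | 5-hydroxy-7-methoxy-8-(3-methylbut-2-en-1-yl)-2-[4-(triisopropylsilyloxy)phenyl]-4H-chromen-4-one | COc1cc(O)c2c(c1CC=C(C)C)oc(-c1ccc(O[Si](C(C)C)(C(C)C)C(C)C)cc1)cc2=O
F9 | step 9 | 5-(tert-butyldimethylsilyloxy)-7-methoxy-8-(3-methylbut-2-en-1-yl)-2-[4-(triisopropylsilyloxy)phenyl]-4H-chromen-4-one | COc1cc(O[Si](C)(C)C(C)(C)C)c2c(c1CC=C(C)C)oc(-c1ccc(O[Si](C(C)C)(C(C)C)C(C)C)cc1)cc2=O
F10 | step 9 | (2S)-5-(tert-butyldimethylsilyloxy)-4-[diethoxy(methyl)silyloxy]-7-methoxy-8-(3-methylbut-2-en-1-yl)-2-[4-(triisopropylsilyloxy)phenyl]-2H-chromene (not isolated) | COc1cc(O[Si](C)(C)C(C)(C)C)c2c(c1CC=C(C)C)O[C@H](c1ccc(O[Si](C(C)C)(C(C)C)C(C)C)cc1)C=C2O[Si](C)(OCC)OCC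
F11 | step 9 | (2S)-5-(tert-butyldimethylsilyloxy)-7-methoxy-8-(3-methylbut-2-en-1-yl)-2-[4-(triisopropylsilyloxy)phenyl]chroman-4-one | COc1cc(O[Si](C)(C)C(C)(C)C)c2c(c1CC=C(C)C)O[C@H](c1ccc(O[Si](C(C)C)(C(C)C)C(C)C)cc1)CC2=O
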